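**Retrosynthetic overview**

1. 25 ⇐ 24 ⇐ 23 (desilylation, Pinnick oxidation); 23 ⇐ acyclic, achiral (Z)-enal 22 by one enantioselective intramolecular Diels–Alder reaction that forms C1–C14 and C11–C15 together (locants of bicyclo[9.3.1]pentadecane: C1 and C11 bridgeheads, C15 the one-carbon bridge).
2. Enabling feature: ring C1–C14–C13=C12–C11–C15 is a cyclohexene with its double bond opposite the C1–C15 bond and a carbonyl carbon on C15, a Diels–Alder retron. The nine carbons C2–C10 are then only a tether from diene terminus C11 to dienophile β-carbon C1, so both bridges fall away at once.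
3. Ring order: no ring exists before step 12; the cyclohexene and the 12-membered ring (C1–C11 plus C15) close in the same event, the 12-ring being completed by the C11–C15 bond.
4. 22 ⇐ allylic bromide 17 + propargyl alcohol + homoprenyl Grignard reagent (anti-carbomagnesiation/allylation fixes the (Z)-dienophile); 17 ⇐ 10 (propargylation, methylalumination: 3E); 10 ⇐ dienol 7 (7Z from the commercial enynol) + iododiene 5 (diene geometry from a second anti-carbomagnesiation).

Key step: step 12

Assumption: the (S)-oxazaborolidinium catalyst is taken to deliver the diene to the Re face at C2 of a 2-alkylenal, as with 2-methylacrolein; the (R)-antipode is equally available should a first run show the opposite sense.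

**Route**

Step 1
Reactants: 1 prop-2-yn-1-ol; 2 vinylmagnesium bromide
Product: 4 (2Z)-2-(iodomethylidene)but-3-en-1-ol, via chelated dienylmagnesium alkoxide 3 (not isolated)
Conditions: 2 (2.5 equiv), CuI (10 mol %), THF, −20 °C → rt; then I2, −78 → 0 °C
Reagents that add atoms: iodine, II
Why: Hydroxyl-directed anti-carbomagnesiation of the propargylic alkoxide puts the vinyl group on the internal carbon and holds magnesium cis to CH2O in a five-membered chelate, so iodinolysis with retention should give the (Z)-iodide.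

Step 2
Reactants: 4
Product: 5 tert-butyl{[(2Z)-2-(iodomethylidene)but-3-en-1-yl]oxy}diphenylsilane
Conditions: TBDPSCl, imidazole, CH2Cl2, 0 °C → rt
Reagents that add atoms: tert-butyl(chloro)diphenylsilane, CC(C)(C)[Si](Cl)(c1ccccc1)c1ccccc1
Why: Standard silylation of a primary alcohol gives an ether that should survive the organometallic, Lewis-acid and chlorite steps that follow.

Step 3
Reactants: 6 (2Z)-3-methylpent-2-en-4-yn-1-ol
Product: 7 (2Z)-3-methylpenta-2,4-dien-1-ol
Conditions: H2 (1 atm), Pd/CaCO3 poisoned with Pb(OAc)2, quinoline, EtOAc, rt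
Reagents that add atoms: none
Why: Lindlar semihydrogenation should stop at the vinyl group and leave the (Z)-trisubstituted alkene of the starting material untouched.

Step 4
Reactants: 7; 5
Product: 9 (2Z,6Z)-7-{[tert-butyl(diphenyl)silyl]oxymethyl}-3-methylnona-2,6,8-trien-1-ol, via bis-borylated pentenol 8 (not isolated)
Conditions: 9-BBN (2.2 equiv), THF, 0 °C → rt; then aq. Cs2CO3, 5, Pd(dppf)Cl2 (5 mol %), AsPh3, DMF, rt
Reagents that add atoms: none
Why: 9-BBN adds anti-Markovnikov to the monosubstituted terminus of the diene far faster than to the trisubstituted alkene, and the primary alkylborane couples with the alkenyl iodide with retention (B-alkyl Suzuki–Miyaura coupling).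

Step 5
Reactants: 9
Product: 10 (2Z,6Z)-1-bromo-7-{[tert-butyl(diphenyl)silyl]oxymethyl}-3-methylnona-2,6,8-triene
Conditions: CBr4, PPh3, CH2Cl2, −20 → 0 °C
Reagents that add atoms: tetrabromomethane, BrC(Br)(Br)Br
Why: Appel bromination of a primary allylic alcohol under cold, neutral conditions should keep the (Z)-geometry and the silyl ether.

Step 6
Reactants: 10; 11 trimethyl(prop-1-yn-1-yl)silane
Product: 13 (5Z,9Z)-10-{[tert-butyl(diphenyl)silyl]oxymethyl}-6-methyl-1-(trimethylsilyl)dodeca-5,9,11-trien-1-yne, via lithiated silylpropyne 12 (not isolated)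
Conditions: 11, n-BuLi, THF, −78 °C; then 10, −78 → 0 °C
Reagents that add atoms: none
Why: SN2 alkylation of the primary allylic bromide by the propargylic lithium reagent, whose silyl group blocks the allenyl terminus, should proceed without allylic transposition.

Step 7
Reactants: 13
Product: 14 (5Z,9Z)-10-{[tert-butyl(diphenyl)silyl]oxymethyl}-6-methyldodeca-5,9,11-trien-1-yne
Conditions: K2CO3, MeOH, rt
Reagents that add atoms: none
Why: Base-catalysed protodesilylation of the alkynylsilane leaves the TBDPS ether intact.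

Step 8
Reactants: 14
Product: 16 (2E,6Z,10Z)-11-{[tert-butyl(diphenyl)silyl]oxymethyl}-3,7-dimethyltrideca-2,6,10,12-tetraen-1-ol, via alkenyldimethylalane 15 (not isolated)
Conditions: Me3Al (2.5 equiv), Cp2ZrCl2 (25 mol %), CH2Cl2, 0 °C → rt; then n-BuLi, THF, −78 °C; (CH2O)n, −78 °C → rt
Reagents that add atoms: trimethylaluminium, C[Al](C)C; formaldehyde (as paraformaldehyde), C=O
Why: Zirconium-catalysed methylalumination adds Me and Al syn across the terminal alkyne with Me on the internal carbon, and hydroxymethylation of the derived alanate with retention should set the (E)-trisubstituted allylic alcohol (Negishi carboalumination).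

Step 9
Reactants: 16
Product: 17 (2E,6Z,10Z)-1-bromo-11-{[tert-butyl(diphenyl)silyl]oxymethyl}-3,7-dimethyltrideca-2,6,10,12-tetraene
Conditions: CBr4, PPh3, CH2Cl2, −20 °C
Reagents that add atoms: tetrabromomethane, BrC(Br)(Br)Br
Why: Appel bromination of the primary (E)-allylic alcohol, as in step 5.

Step 10
Reactants: 1 prop-2-yn-1-ol; 18 5-bromo-2-methylpent-2-ene; 17
Product: 21 (2Z,5E,9Z,13Z)-14-{[tert-butyl(diphenyl)silyl]oxymethyl}-6,10-dimethyl-2-(4-methylpent-3-en-1-yl)hexadeca-2,5,9,13,15-pentaen-1-ol, via homoprenylmagnesium bromide 19 (not isolated), via chelated alkenylmagnesium alkoxide 20 (not isolated)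
Conditions: 18 (3.9 equiv), Mg, THF, rt; then 1 (2.0 equiv), CuI (10 mol %), Et2O–THF, −10 °C → rt; then 17 (1.0 equiv), −40 → 0 °C
Reagents that add atoms: none
Why: Copper-catalysed anti-carbomagnesiation of the propargylic alkoxide gives the chelate with magnesium cis to CH2O, and its copper-catalysed SN2 allylation with retention should place the new CH2 cis to CH2OH, which is the (Z)-geometry the dienophile needs.

Step 11
Reactants: 21
Product: 22 (2Z,5E,9Z,13Z)-14-{[tert-butyl(diphenyl)silyl]oxymethyl}-6,10-dimethyl-2-(4-methylpent-3-en-1-yl)hexadeca-2,5,9,13,15-pentaenal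
Conditions: Dess–Martin periodinane, NaHCO3, CH2Cl2, 0 °C; filtered cold and used at once
Reagents that add atoms: none
Why: Buffered Dess–Martin oxidation of the allylic alcohol is neutral and cold, which should avoid Z to E isomerisation of the 2-alkylenal.

Step 12
Reactants: 22
Product: 23 (1S,3E,7Z,11S,15S)-12-{[tert-butyl(diphenyl)silyl]oxymethyl}-4,8-dimethyl-15-(4-methylpent-3-en-1-yl)bicyclo[9.3.1]pentadeca-3,7,12-triene-15-carbaldehyde
Conditions: (S)-oxazaborolidine from (S)-diphenylprolinol and 2-methylphenylboronic acid, activated by Tf2NH (50 mol %), CH2Cl2, 22 added over 8 h (stationary concentration below 1 mM), −60 → −40 °C; Et3N quench at −40 °C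
Reagents that add atoms: none
Why: Proposed new method: the cationic boron Lewis acid binds the formyl oxygen of the s-trans (Z)-enal (formyl C–H···O contact to the catalyst), lowers the LUMO of C2=C3 of 22 and lets the tethered diene add in a concerted, asynchronous [4+2] event in which the β-carbon C3 bonds first to the unsubstituted diene terminus C16 and C2 then bonds to C13; the closest known reaction types are the oxazaborolidinium-catalysed Diels–Alder reaction of 2-alkylacroleins with acyclic dienes, its transannular version, and Lewis-acid-promoted macrocyclising intramolecular Diels–Alder reactions. The cyclohexene closes by this [4+2] cycloaddition (new bonds C1–C14 and C11–C15 of 23), and the 12-membered ring closes in the same act through C11–C15 in the bridged mode of a terminally tethered triene, the nine-carbon tether ending as the 1,3-bridge and the enal α-carbon as the one-atom bridge C15. C1 and C15 are fixed relative to each other by the (Z)-dienophile geometry (suprafacial addition keeps tether carbon C2 cis to CHO), C11 relative to both by the exo-formyl transition state with the diene substituent outside, and the absolute configuration by the catalyst, whose aryl group should cover the Si face at the enal α-carbon so that the diene adds to the Re face. The step needs (a) ortho regiochemistry, secured by the 1-alkyl substituent of the diene and the polarised β-carbon and reinforced because the alternative would close a more strained 11-membered ring, (b) the exo mode, favoured because the catalyst-bound formyl group and the tether both stay clear of the CH2OSi group on the diene and because only this mode leads to the trans-bridged 12-ring with a gauche–anti sequence at C15 instead of a syn-pentane turn, and (c) cyclisation over dimerisation, secured by slow addition at high dilution.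

Step 13
Reactants: 23
Product: 24 (1S,3E,7Z,11S,15S)-12-{[tert-butyl(diphenyl)silyl]oxymethyl}-4,8-dimethyl-15-(4-methylpent-3-en-1-yl)bicyclo[9.3.1]pentadeca-3,7,12-triene-15-carboxylic acid
Conditions: NaClO2, NaH2PO4, 2-methylbut-2-ene (excess), t-BuOH–H2O, 0 °C → rt
Reagents that add atoms: sodium chlorite, [Na+].[O-]Cl=O
Why: Pinnick oxidation should convert the non-enolisable aldehyde into the acid while the scavenger keeps HOCl from the alkenes, and the quaternary centre cannot epimerise.

Step 14
Reactants: 24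
Product: 25 (1S,3E,7Z,11S,15S)-12-(hydroxymethyl)-4,8-dimethyl-15-(4-methylpent-3-en-1-yl)bicyclo[9.3.1]pentadeca-3,7,12-triene-15-carboxylic acid
Conditions: Bu4NF, THF, 0 °C → rt; aq. citric acid work-up
Reagents that add atoms: none
Why: Fluoride-mediated cleavage of the primary silyl ether should free the alcohol without touching any stereocentre.

**Compound list**

1 | prop-2-yn-1-ol | C#CCO | starting material
2 | vinylmagnesium bromide | C=C[Mg]Br | starting material
3 | 4-ethenyl-2,5-dihydro-1,2-oxamagnesole (chelated dienylmagnesium alkoxide) | C=CC1=C[Mg]OC1 | intermediate (not isolated)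
4 | (2Z)-2-(iodomethylidene)but-3-en-1-ol | OC/C(C=C)=C\I | intermediate
5 | tert-butyl{[(2Z)-2-(iodomethylidene)but-3-en-1-yl]oxy}diphenylsilane | CC(C)(C)[Si](c1ccccc1)(c1ccccc1)OC/C(C=C)=C\I | intermediate
6 | (2Z)-3-methylpent-2-en-4-yn-1-ol | OC/C=C(C)\C#C | starting material
7 | (2Z)-3-methylpenta-2,4-dien-1-ol | OC/C=C(C)\C=C | intermediate
8 | 9-{[(2Z)-5-(9-borabicyclo[3.3.1]nonan-9-yl)-3-methylpent-2-en-1-yl]oxy}-9-borabicyclo[3.3.1]nonane | C(/C=C(C)\CCB1C2CCCC1CCC2)OB1C2CCCC1CCC2 | intermediate (not isolated)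
9 | (2Z,6Z)-7-{[tert-butyl(diphenyl)silyl]oxymethyl}-3-methylnona-2,6,8-trien-1-ol | OC/C=C(C)\CC/C=C(/C=C)CO[Si](c1ccccc1)(c1ccccc1)C(C)(C)C | intermediate
10 | (2Z,6Z)-1-bromo-7-{[tert-butyl(diphenyl)silyl]oxymethyl}-3-methylnona-2,6,8-triene | BrC/C=C(C)\CC/C=C(/C=C)CO[Si](c1ccccc1)(c1ccccc1)C(C)(C)C | intermediate
11 | trimethyl(prop-1-yn-1-yl)silane | CC#C[Si](C)(C)C | starting material
12 | (3-lithioprop-1-yn-1-yl)trimethylsilane | [Li]CC#C[Si](C)(C)C | intermediate (not isolated)
13 | (5Z,9Z)-10-{[tert-butyl(diphenyl)silyl]oxymethyl}-6-methyl-1-(trimethylsilyl)dodeca-5,9,11-trien-1-yne | C[Si](C)(C)C#CCC/C=C(C)\CC/C=C(/C=C)CO[Si](c1ccccc1)(c1ccccc1)C(C)(C)C | intermediate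
14 | (5Z,9Z)-10-{[tert-butyl(diphenyl)silyl]oxymethyl}-6-methyldodeca-5,9,11-trien-1-yne | C#CCC/C=C(C)\CC/C=C(/C=C)CO[Si](c1ccccc1)(c1ccccc1)C(C)(C)C | intermediate
15 | [(1E,5Z,9Z)-10-{[tert-butyl(diphenyl)silyl]oxymethyl}-2,6-dimethyldodeca-1,5,9,11-tetraen-1-yl]dimethylalumane | C[Al](C)/C=C(\C)CC/C=C(C)\CC/C=C(/C=C)CO[Si](c1ccccc1)(c1ccccc1)C(C)(C)C | intermediate (not isolated)
16 | (2E,6Z,10Z)-11-{[tert-butyl(diphenyl)silyl]oxymethyl}-3,7-dimethyltrideca-2,6,10,12-tetraen-1-ol | OC/C=C(\C)CC/C=C(C)\CC/C=C(/C=C)CO[Si](c1ccccc1)(c1ccccc1)C(C)(C)C | intermediate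
17 | (2E,6Z,10Z)-1-bromo-11-{[tert-butyl(diphenyl)silyl]oxymethyl}-3,7-dimethyltrideca-2,6,10,12-tetraene | BrC/C=C(\C)CC/C=C(C)\CC/C=C(/C=C)CO[Si](c1ccccc1)(c1ccccc1)C(C)(C)C | intermediate
18 | 5-bromo-2-methylpent-2-ene | CC(C)=CCCBr | starting material
19 | (4-methylpent-3-en-1-yl)magnesium bromide | CC(C)=CCC[Mg]Br | intermediate (not isolated)
20 | 4-(4-methylpent-3-en-1-yl)-2,5-dihydro-1,2-oxamagnesole (chelated alkenylmagnesium alkoxide) | CC(C)=CCCC1=C[Mg]OC1 | intermediate (not isolated)
21 | (2Z,5E,9Z,13Z)-14-{[tert-butyl(diphenyl)silyl]oxymethyl}-6,10-dimethyl-2-(4-methylpent-3-en-1-yl)hexadeca-2,5,9,13,15-pentaen-1-ol | CC(C)=CCC/C(CO)=C/C/C=C(\C)CC/C=C(C)\CC/C=C(/C=C)CO[Si](c1ccccc1)(c1ccccc1)C(C)(C)C | intermediate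
22 | (2Z,5E,9Z,13Z)-14-{[tert-butyl(diphenyl)silyl]oxymethyl}-6,10-dimethyl-2-(4-methylpent-3-en-1-yl)hexadeca-2,5,9,13,15-pentaenal | CC(C)=CCC/C(C=O)=C/C/C=C(\C)CC/C=C(C)\CC/C=C(/C=C)CO[Si](c1ccccc1)(c1ccccc1)C(C)(C)C | intermediate
23 | (1S,3E,7Z,11S,15S)-12-{[tert-butyl(diphenyl)silyl]oxymethyl}-4,8-dimethyl-15-(4-methylpent-3-en-1-yl)bicyclo[9.3.1]pentadeca-3,7,12-triene-15-carbaldehyde | CC(C)=CCC[C@]1(C=O)[C@@H]2CC=C(CO[Si](c3ccccc3)(c3ccccc3)C(C)(C)C)[C@@H]1CC/C(C)=C\CC/C(C)=C/C2 | intermediate
24 | (1S,3E,7Z,11S,15S)-12-{[tert-butyl(diphenyl)silyl]oxymethyl}-4,8-dimethyl-15-(4-methylpent-3-en-1-yl)bicyclo[9.3.1]pentadeca-3,7,12-triene-15-carboxylic acid | CC(C)=CCC[C@]1(C(=O)O)[C@@H]2CC=C(CO[Si](c3ccccc3)(c3ccccc3)C(C)(C)C)[C@@H]1CC/C(C)=C\CC/C(C)=C/C2 | intermediate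
25 | (1S,3E,7Z,11S,15S)-12-(hydroxymethyl)-4,8-dimethyl-15-(4-methylpent-3-en-1-yl)bicyclo[9.3.1]pentadeca-3,7,12-triene-15-carboxylic acid | CC(C)=CCC[C@]1(C(=O)O)[C@@H]2CC=C(CO)[C@@H]1CC/C(C)=C\CC/C(C)=C/C2 | target

**Step count and risks**

Total step count: 14. Longest linear sequence: 13 steps (steps 1 and 2, then steps 4 to 14, from 1 and 2; the branch from 6 through step 3 joins at step 4).

Steps most likely to fail:

Step 12. Face selection by the catalyst may be eroded, because the substituent cis to the formyl group lies where the catalyst binds. The strong Lewis acid may also isomerise the (Z)-enal or trigger carbonyl-ene attack of the isopropylidene group on the activated formyl group of 22 or 23. The fallback gives up catalyst control and uses known chemistry (it does not remove the dependence on the exo mode). It sets out from 22: Me2AlCl (1.1 equiv), CH2Cl2, 1 mM, −78 → −20 °C, an aluminium-Lewis-acid-promoted macrocyclising intramolecular Diels–Alder reaction, should give the racemate, that is 23 together with its antipode, the (1R,11R,15R)-aldehyde F1. Pinnick oxidation as in step 13 gives 24 together with the (1R,11R,15R)-acid F2. With (R)-1-phenylethylamine in EtOAc the two acids form the (R)-1-phenylethylammonium salt of 24 F3 and the (R)-1-phenylethylammonium salt of the antipodal acid F4, which are separated by fractional crystallisation. Acidification of F3 (aq. HCl) returns 24, where the route is rejoined before step 14.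

Step 10. The chelated alkenylmagnesium is a weak nucleophile, so unconsumed alkyl Grignard reagent may take the bromide first, or the copper-mediated substitution may run with allylic transposition. The fallback separates the two events; it sets out from 1 and 18 and comes back at 21. The chelate 20 is quenched with I2 to give (2Z)-3-iodo-2-(4-methylpent-3-en-1-yl)prop-2-en-1-ol F5, which 3,4-dihydro-2H-pyran/PPTS converts into the tetrahydropyranyl ether of the iodo alcohol F6. t-BuLi (Et2O, −78 °C) gives the alkenyllithium F7 and ZnCl2 the alkenylzinc chloride F8. F8 couples with 17 under Pd(PPh3)4 (Negishi alkenyl–allyl coupling, retention on both partners) to the tetrahydropyranyl ether of 21 F9, and PPTS/MeOH returns 21.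

Step 8. Me3Al with the zirconocene may carbometalate the conjugated diene or ionise the allylic silyl ether beside it. The fallback builds the (E)-olefin without aluminium Lewis acids and replaces steps 6 to 8; it sets out from 10 and comes back at 16. The dianion of ethyl acetoacetate (NaH, then n-BuLi, THF, 0 °C) is alkylated by 10 at its terminal carbon to give the β-keto ester F10. NaH/ClP(O)(OEt)2 (Et2O, 0 °C) gives the (Z)-enol phosphate F11, Me2CuLi (Et2O, −78 → −45 °C) replaces the phosphate with retention to give the (2E)-ester F12, and i-Bu2AlH (CH2Cl2, −78 °C) returns 16.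

**Further compounds**

F1 | step 12 | (1R,3E,7Z,11R,15R)-12-{[tert-butyl(diphenyl)silyl]oxymethyl}-4,8-dimethyl-15-(4-methylpent-3-en-1-yl)bicyclo[9.3.1]pentadeca-3,7,12-triene-15-carbaldehyde | CC(C)=CCC[C@@]1(C=O)[C@H]2CC=C(CO[Si](c3ccccc3)(c3ccccc3)C(C)(C)C)[C@H]1CC/C(C)=C\CC/C(C)=C/C2
F2 | step 12 | (1R,3E,7Z,11R,15R)-12-{[tert-butyl(diphenyl)silyl]oxymethyl}-4,8-dimethyl-15-(4-methylpent-3-en-1-yl)bicyclo[9.3.1]pentadeca-3,7,12-triene-15-carboxylic acid | CC(C)=CCC[C@@]1(C(=O)O)[C@H]2CC=C(CO[Si](c3ccccc3)(c3ccccc3)C(C)(C)C)[C@H]1CC/C(C)=C\CC/C(C)=C/C2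
F3 | step 12 | (1R)-1-phenylethan-1-aminium salt of 24 | C[C@@H]([NH3+])c1ccccc1.CC(C)=CCC[C@]1(C([O-])=O)[C@@H]2CC=C(CO[Si](c3ccccc3)(c3ccccc3)C(C)(C)C)[C@@H]1CC/C(C)=C\CC/C(C)=C/C2
F4 | step 12 | (1R)-1-phenylethan-1-aminium salt of the (1R,11R,15R)-acid | C[C@@H]([NH3+])c1ccccc1.CC(C)=CCC[C@@]1(C([O-])=O)[C@H]2CC=C(CO[Si](c3ccccc3)(c3ccccc3)C(C)(C)C)[C@H]1CC/C(C)=C\CC/C(C)=C/C2
F5 | step 10 | (2Z)-3-iodo-2-(4-methylpent-3-en-1-yl)prop-2-en-1-ol | CC(C)=CCC/C(CO)=C/I
F6 | step 10 | 2-{[(2Z)-3-iodo-2-(4-methylpent-3-en-1-yl)prop-2-en-1-yl]oxy}oxane | CC(C)=CCC/C(COC1CCCCO1)=C/I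
F7 | step 10 | [(1Z)-2-(4-methylpent-3-en-1-yl)-3-(oxan-2-yloxy)prop-1-en-1-yl]lithium | CC(C)=CCC/C(COC1CCCCO1)=C/[Li]
F8 | step 10 | [(1Z)-2-(4-methylpent-3-en-1-yl)-3-(oxan-2-yloxy)prop-1-en-1-yl]zinc chloride | CC(C)=CCC/C(COC1CCCCO1)=C/[Zn]Cl
F9 | step 10 | tetrahydropyranyl ether of 21 | CC(C)=CCC/C(COC1CCCCO1)=C/C/C=C(\C)CC/C=C(C)\CC/C=C(/C=C)CO[Si](c1ccccc1)(c1ccccc1)C(C)(C)C
F10 | step 8 | ethyl (6Z,10Z)-11-{[tert-butyl(diphenyl)silyl]oxymethyl}-7-methyl-3-oxotrideca-6,10,12-trienoate | CCOC(=O)CC(=O)CC/C=C(C)\CC/C=C(/C=C)CO[Si](c1ccccc1)(c1ccccc1)C(C)(C)C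
F11 | step 8 | ethyl (2Z,6Z,10Z)-11-{[tert-butyl(diphenyl)silyl]oxymethyl}-3-[(diethoxyphosphoryl)oxy]-7-methyltrideca-2,6,10,12-tetraenoate | CCOC(=O)/C=C(\OP(=O)(OCC)OCC)CC/C=C(C)\CC/C=C(/C=C)CO[Si](c1ccccc1)(c1ccccc1)C(C)(C)C
F12 | step 8 | ethyl (2E,6Z,10Z)-11-{[tert-butyl(diphenyl)silyl]oxymethyl}-3,7-dimethyltrideca-2,6,10,12-tetraenoate | CCOC(=O)/C=C(\C)CC/C=C(C)\CC/C=C(/C=C)CO[Si](c1ccccc1)(c1ccccc1)C(C)(C)C
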